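The easy step with these readings is to add them up before fitting anything.

- theta: starting material 23 mM; partner 1.8 equiv; scavenger 0.80 equiv; the very flask that is asked about, followed so far
- flask: starting material 23 mM; partner 1.80 equiv; scavenger 0.800 equiv; time 15 h

- theta (time / h: starting material / %, mono adduct / %): 1.50: 87, 1; 3.00: 79, 12; 5.00: 71, 16; 6.00: 72, 16; 8.00: 65, 23

(readings scatter by 2 percentage points)

- a reading or a percentage of mono adduct counts all its forms, free or not
- a reading of starting material is of its free form alone

- how much starting material there is at 15 h, in percent of the starting material charged
- how much mono adduct there is at 15 h, in percent of the starting material charged
- how much double product there is at 15 h, in percent of the starting material charged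

Two chemists add differently. The first adds starting material and mono adduct as fractions of the charge and finds a steady 88.4% on average. The forecast is hers: “The sum A + M sits flat at about 88% from the first reading”. It gives 52% of starting material, bound form counted (range 44% to 58%), 37% of mono adduct (30% to 44%) and 11% of double product (3% to 20%).

The second chemist notes that a reading of starting material sees the free form, while mono adduct is read in all its forms. If starting material is held on a mono adduct, it therefore vanishes from view. So he keeps a pair sum, free starting material plus mono adduct counted as two, and averages it over the run: 102%. That is close to the charge, though single sums run from 89.0% to 111%, a wider spread than hers. From the charge through the last reading, free starting material falls by 0.0538 /h. His reckoning for this flask at 15 h is 44.6% free, so mono adduct is 28.7%, with double product below about 2 percentage points.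

This flask gives 42.9% of free starting material, 29.4% of mono adduct and 0.699% of double product.

    starting material + partner → mono adduct + released group (k = 2.47 × 10⁻⁴ /M/s)
    partner + mono adduct → double product + released group (k = 3.47 × 10⁻⁴ /M/s)
    partner + released group ⇌ idle adduct A, settled at all times (K = 3360 /M)
    scavenger + released group → scavenged by-product (k = 0.0604 /M/s)
    starting material + mono adduct ⇌ idle adduct B, settled at all times (K = 1100 /M)
    released group → by-product carried off (k = 2.10 × 10⁻⁵ /s)

His 28.7% of mono adduct lies nearer this flask's 29.4% than the forecast's 37% does; this flask's pair sum is 102%, and idle adduct B, the resting state of mono adduct, stands at 53.9%, both members counted. Read at 25 h, the same flask has 28.8% free, so the pair sum predicts 36.6% of mono adduct against 36.9%. Her flat gap fits one stretch of this flask, as the gap grows from 4.88% at 1.50 h to 15.6% at 6.00 h, passing her value. The time allowed is at most the largest single effect on this flask's mono adduct, not the main reason it stays low: left ten times as long, 29.4% becomes 35.6%, a gain of 6.1 points, which is 8.8% of what is missing.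

Readings and results are calculated from invented constants, noise included.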